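The constant I looked for in ash, cedar and maple was no rate constant but a ratio of two amounts: the plateau of left-handed product and the partner charged, both in percent of the two substrates together.

| flask | left-handed substrate | right-handed substrate | partner | free catalyst | remark | time |
|---|---|---|---|---|---|---|
| ash | 0.22 M | 0.22 M | 0.22 M | 0.25 mM | run made earlier |  |
| cedar | 0.22 M | 0.22 M | 0.22 M | 0.40 mM | run made earlier |  |
| maple | 0.33 M | 0.33 M | 0.22 M | 0.18 mM | run made earlier |  |
| flask | 0.22 M | 0.22 M | 0.220 M | 0.18 mM |  | 12 h |

- ash (time / h: left-handed product / %, left-handed substrate / %): 3.00: 22.3, 25.4; 6.00: 28.8, 22.4; 8.00: 28.6, 21.2; 12.0: 28.0, 21.0; 15.0: 28.1, 22.0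
- cedar (time / h: left-handed product / %, left-handed substrate / %): 1.33: 21.3, 28.7; 4.00: 30.3, 22.6; 6.00: 30.0, 18.4; 10.0: 31.1, 17.0; 15.0: 31.1, 17.6
- maple (time / h: left-handed product / %, left-handed substrate / %): 1.00: 8.2, 41.9; 2.00: 11.8, 37.7; 4.00: 17.2, 33.0; 8.00: 20.3, 30.3; 15.0: 19.2, 31.1

(scatter of a reading: 1 percentage point)

- free catalyst is single-handed; left-handed substrate and right-handed substrate are mirror images of each other, charged as a racemate, each of them at the stated concentration

* amount of left-handed product in the flask at 12 h, in percent of the left-handed substrate and right-handed substrate together charged
* amount of left-handed substrate in the flask at 12 h, in percent of the left-handed substrate and right-handed substrate together charged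

In ash, left-handed product stood flat from 6.00 h, and with left-handed substrate it summed to about 50.0%. Raising the catalyst from 0.25 mM in ash to 0.40 mM in cedar moved the last product reading from 28.1% to 31.1%. Maple, with partner at 33.3%, ended lower than ash, at 19.2%. I therefore took partner for the limiting reagent and reckoned with the partner yield, the plateau of left-handed product per partner charged:

ash plateau, mean of the last three readings: 28.2%

partner charged: 50.0%

partner yield: 0.565

Scaled inversely to the catalyst, ash's plateau time became 8.33 h for the flask, less than the 12 h asked, so I counted on the plateau:

left-handed product: 0.565 × 50.0% = 28.2%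

left-handed substrate: 21.8%

The forecast gave 27.2% and 22.8%, lower in product than my figure, on the ground that “The flask has ash's stoichiometry but less catalyst”.

The flask gave 27.2% of left-handed product and 22.8% of left-handed substrate.

    free catalyst + right-handed substrate ⇌ catalyst intermediate B (K = 2.40 /M, k = 12.0 /M/s)
    free catalyst + left-handed substrate ⇌ catalyst intermediate A (K = 4.10 /M, k = 170 /M/s)
    partner + catalyst intermediate B → free catalyst + right-handed product (k = 0.490 /M/s)
    partner + catalyst intermediate A → free catalyst + left-handed product (k = 1.10 /M/s)
    partner → decomposed reagent (k = 2.80 × 10⁻⁵ /s)

The partner yield of the flask came to 0.544, against 0.565 read from ash. The backward run from catalyst intermediate B to free catalyst + right-handed substrate is the main reason the flask reached this much left-handed product: in a run of the flask with that step taken away, left-handed product came to 2.01% instead of 27.2%. Carried to the neighbour flask charged with 0.055 M of partner, the yield from ash gave 7.06% of left-handed product, and that flask held 7.41%.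

The readings are calculated from invented constants; scatter was added.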